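**Strategy.** The route rests on disconnecting the aryl–C6 bond (3,7-dioxabicyclo[3.3.0]octane numbering: C1 bears OAc, C2 and C6 the aryl groups; ring A = C5–C6–O7–C8–C1, ring B = C1–C2–O3–C4–C5). C6 is an acetal carbon in disguise, flanked by O7 and the bridgehead C5–H. Ionising lactol acetate 13 gives a ring-A oxocarbenium ion that unprotected guaiacol attacks para to its OH on the convex face of the cis-fused bicycle. This sets C6 and completes the skeleton with the tertiary acetate in place. Acetate 13 comes from an (R)-vinyl lactone and O-benzylvanillin by aldol condensation, reduction, asymmetric epoxidation with ring-B closure and ozonolysis.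

Key step: step 7

Remark: the target is read as the (1R,2S,5S,6R) isomer with both aryl groups on the convex face (cis to H5 and to the C1 acetate); because the arene partner is used as the free phenol, the tertiary acetate is installed before the coupling.

**Step 1**
Reactants: 1 furan-2(5H)-one; 2 potassium vinyltrifluoroborate
Product: 3 (R)-4-ethenyloxolan-2-one
Conditions: [Rh(cod)2]BF4 (3 mol %), (R)-BINAP (3.3 mol %), toluene/H2O 10:1, 100 °C
Reagents that add atoms: none
Why: Rh-catalysed asymmetric conjugate addition of an alkenylboron reagent to an α,β-unsaturated lactone (Hayashi–Miyaura reaction), in which the vinyl–Rh species adds to the butenolide face selected by the ligand ((R)-BINAP is expected, by analogy with cyclic enones, to give the (R)-lactone) and so sets the centre that becomes C5.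

**Step 2**
Reactants: 3 (R)-4-ethenyloxolan-2-one; 4 4-(benzyloxy)-3-methoxybenzaldehyde
Product: 7 (3E,4S)-3-[4-(benzyloxy)-3-methoxybenzylidene]-4-ethenyloxolan-2-one, via aldol adduct 5 (not isolated), via mesylate 6 (not isolated)
Conditions: LiN(SiMe3)2 (1.1 equiv), THF, −78 °C; then 4; then MsCl (1.2 equiv), −78 → 0 °C; then DBU (2.5 equiv), 0 °C → rt
Reagents that add atoms: none
Why: aldol addition of the lactone lithium enolate followed by mesylation and E1cB elimination (aldol condensation) should give the thermodynamically favoured (E)-arylidene lactone (aryl anti to the carbonyl), while the C4 stereocentre is not acidic under these conditions and is untouched.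

**Step 3**
Reactants: 7 (3E,4S)-3-[4-(benzyloxy)-3-methoxybenzylidene]-4-ethenyloxolan-2-one
Product: 8 (2E,3S)-2-[4-(benzyloxy)-3-methoxybenzylidene]-3-ethenylbutane-1,4-diol
Conditions: i-Bu2AlH (4.5 equiv), CH2Cl2, −78 → 0 °C; aq. KNaC4H4O6 work-up
Reagents that add atoms: none
Why: i-Bu2AlH reduces the conjugated lactone by 1,2-hydride delivery through the lactol and the enal to the allylic 1,4-diol without touching the alkenes, so the alkene geometry and the stereocentre are retained.

**Step 4**
Reactants: 8 (2E,3S)-2-[4-(benzyloxy)-3-methoxybenzylidene]-3-ethenylbutane-1,4-diol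
Product: 10 (2S,3R,4R)-2-[4-(benzyloxy)-3-methoxyphenyl]-4-ethenyl-3-(hydroxymethyl)oxolan-3-ol, via epoxy diol 9 (not isolated)
Conditions: Ti(OiPr)4 (0.2 equiv), D-(−)-diethyl tartrate (0.24 equiv), t-BuOOH (1.5 equiv), 4 Å molecular sieves, CH2Cl2, −25 °C; then camphorsulfonic acid (5 mol %), 0 °C
Reagents that add atoms: tert-butyl hydroperoxide CC(C)(C)OO
Why: Sharpless asymmetric epoxidation of the primary allylic alcohol under reagent control (D-tartrate) should give the (2R,3R)-epoxide 9, whose benzylic carbon is then opened with inversion by the 1,4-related hydroxymethyl group (C3-selective opening of a 2,3-epoxy alcohol, five-membered ether closure), which sets C1 (tertiary OH, R) and C2 (aryl cis to that OH, S) of ring B.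

**Step 5**
Reactants: 10 (2S,3R,4R)-2-[4-(benzyloxy)-3-methoxyphenyl]-4-ethenyl-3-(hydroxymethyl)oxolan-3-ol
Product: 12 (1R,2S,5R)-2-[4-(benzyloxy)-3-methoxyphenyl]-3,7-dioxabicyclo[3.3.0]octane-1,6-diol (C6 anomers), via hydroxy aldehyde 11 (not isolated)
Conditions: O3, CH2Cl2/MeOH 4:1, −78 °C (stopped when 10 is consumed); then Me2S, −78 °C → rt
Reagents that add atoms: ozone [O-][O+]=O
Why: ozonolysis cleaves the terminal vinyl group, which is far more reactive towards ozone than the alkoxyarenes and leaves the 1,2-diol alone, and the aldehyde is trapped at once by the cis hydroxymethyl group as the five-membered lactol, closing ring A with the only possible (cis) ring fusion.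

**Step 6**
Reactants: 12 (1R,2S,5R)-2-[4-(benzyloxy)-3-methoxyphenyl]-3,7-dioxabicyclo[3.3.0]octane-1,6-diol
Product: 13 (1R,2S,5R)-2-[4-(benzyloxy)-3-methoxyphenyl]-3,7-dioxabicyclo[3.3.0]octane-1,6-diyl diacetate (C6 anomers)
Conditions: Ac2O (6 equiv), Et3N (8 equiv), DMAP (0.5 equiv), CH2Cl2, rt → 35 °C
Reagents that add atoms: acetic anhydride CC(=O)OC(C)=O
Why: DMAP-catalysed acylation (Steglich-type nucleophilic catalysis) should esterify both the lactol hydroxyl and the tertiary bridgehead alcohol, which sits on the open convex face, without changing any stereocentre of the skeleton.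

**Step 7**
Reactants: 13 (1R,2S,5R)-2-[4-(benzyloxy)-3-methoxyphenyl]-3,7-dioxabicyclo[3.3.0]octane-1,6-diyl diacetate; 14 guaiacol (2-methoxyphenol)
Product: 15 (1R,2S,5S,6R)-2-[4-(benzyloxy)-3-methoxyphenyl]-6-(4-hydroxy-3-methoxyphenyl)-3,7-dioxabicyclo[3.3.0]octan-1-yl acetate
Conditions: 14 (3 equiv), Me3SiOTf (0.2 equiv), CH2Cl2, −40 → −10 °C
Reagents that add atoms: none
Why: Me3SiOTf ionises the anomeric acetate at C6 to the ring-A oxocarbenium ion (O7=C6+), which is attacked by the free phenol through its carbon para to OH and then rearomatises (Friedel–Crafts C-arylation). The closest known reaction type is the acid-promoted C-arylation of furofuran lactols (samin type) and of glycosyl acetates by phenols (aryl C-glycoside synthesis). No ring is closed in this step; the cis-fused bicycle is already in place and only its acetal carbon C6 reacts. The new stereocentre C6 is controlled by the roof shape of the cis-fused 3,7-dioxabicyclo[3.3.0]octane: the arene should add to the convex face, anti to ring B, which places the aryl group cis to H5 (6R). Site selectivity on guaiacol (para to OH, not ortho or para to OMe) is needed and is secured by the stronger para-directing free hydroxyl and the bulk of the bicyclic cation; any O-aryl acetal formed first re-ionises under the acid and funnels to the C-aryl product. Chemoselectivity over the benzylic C2–O3 bond is also needed and is secured by the electron-withdrawing C1 acetate next to C2 and by the low temperature.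

**Step 8**
Reactants: 15 (1R,2S,5S,6R)-2-[4-(benzyloxy)-3-methoxyphenyl]-6-(4-hydroxy-3-methoxyphenyl)-3,7-dioxabicyclo[3.3.0]octan-1-yl acetate
Product: 16 (1R,2S,5S,6R)-2,6-bis(4-hydroxy-3-methoxyphenyl)-3,7-dioxabicyclo[3.3.0]octan-1-yl acetate
Conditions: H2 (1 atm), Pd/C (10 % Pd), EtOAc, rt, stopped at consumption of 15
Reagents that add atoms: none
Why: hydrogenolysis of the aryl benzyl ether over Pd/C in a neutral aprotic solvent should be much faster than cleavage of the ring benzylic C–O bonds, so the phenol is freed while the acetate and the four stereocentres stay untouched.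

**Compound list**
1 | furan-2(5H)-one | O=C1OCC=C1 | starting material
2 | potassium vinyltrifluoroborate | C=C[B-](F)(F)F.[K+] | starting material
3 | (R)-4-ethenyloxolan-2-one | O=C1OC[C@@H](C=C)C1 | intermediate
4 | 4-(benzyloxy)-3-methoxybenzaldehyde | O=Cc1ccc(OCc2ccccc2)c(OC)c1 | starting material
5 | (4S)-3-{[4-(benzyloxy)-3-methoxyphenyl](hydroxy)methyl}-4-ethenyloxolan-2-one, diastereomers at C3 and the carbinol carbon, not isolated | O=C1OC[C@@H](C=C)C1C(O)c1ccc(OCc2ccccc2)c(OC)c1 | intermediate
6 | [4-(benzyloxy)-3-methoxyphenyl][(4S)-4-ethenyl-2-oxooxolan-3-yl]methyl methanesulfonate, diastereomers, not isolated | O=C1OC[C@@H](C=C)C1C(OS(C)(=O)=O)c1ccc(OCc2ccccc2)c(OC)c1 | intermediate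
7 | (3E,4S)-3-[4-(benzyloxy)-3-methoxybenzylidene]-4-ethenyloxolan-2-one | O=C1OC[C@@H](C=C)/C1=C\c1ccc(OCc2ccccc2)c(OC)c1 | intermediate
8 | (2E,3S)-2-[4-(benzyloxy)-3-methoxybenzylidene]-3-ethenylbutane-1,4-diol | OC/C(=C/c1ccc(OCc2ccccc2)c(OC)c1)[C@@H](CO)C=C | intermediate
9 | (2R)-2-[(2R,3R)-3-[4-(benzyloxy)-3-methoxyphenyl]-2-(hydroxymethyl)oxiran-2-yl]but-3-en-1-ol, not isolated | OC[C@]1(O[C@@H]1c2ccc(OCc3ccccc3)c(OC)c2)[C@@H](CO)C=C | intermediate
10 | (2S,3R,4R)-2-[4-(benzyloxy)-3-methoxyphenyl]-4-ethenyl-3-(hydroxymethyl)oxolan-3-ol | OC[C@@]1(O)[C@H](c2ccc(OCc3ccccc3)c(OC)c2)OC[C@H]1C=C | intermediate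
11 | (3R,4R,5S)-5-[4-(benzyloxy)-3-methoxyphenyl]-4-hydroxy-4-(hydroxymethyl)oxolane-3-carbaldehyde, not isolated | OC[C@@]1(O)[C@H](c2ccc(OCc3ccccc3)c(OC)c2)OC[C@H]1C=O | intermediate
12 | (1R,2S,5R)-2-[4-(benzyloxy)-3-methoxyphenyl]-3,7-dioxabicyclo[3.3.0]octane-1,6-diol, C6 anomers | OC1OC[C@@]2(O)[C@H](c3ccc(OCc4ccccc4)c(OC)c3)OC[C@@H]12 | intermediate
13 | (1R,2S,5R)-2-[4-(benzyloxy)-3-methoxyphenyl]-3,7-dioxabicyclo[3.3.0]octane-1,6-diyl diacetate, C6 anomers | CC(=O)OC1OC[C@@]2(OC(C)=O)[C@H](c3ccc(OCc4ccccc4)c(OC)c3)OC[C@@H]12 | intermediate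
14 | guaiacol (2-methoxyphenol) | COc1ccccc1O | starting material
15 | (1R,2S,5S,6R)-2-[4-(benzyloxy)-3-methoxyphenyl]-6-(4-hydroxy-3-methoxyphenyl)-3,7-dioxabicyclo[3.3.0]octan-1-yl acetate | COc1cc([C@@H]2OC[C@@]3(OC(C)=O)[C@H](c4ccc(OCc5ccccc5)c(OC)c4)OC[C@@H]23)ccc1O | intermediate
16 | (1R,2S,5S,6R)-2,6-bis(4-hydroxy-3-methoxyphenyl)-3,7-dioxabicyclo[3.3.0]octan-1-yl acetate | COc1cc([C@@H]2OC[C@@]3(OC(C)=O)[C@H](c4ccc(O)c(OC)c4)OC[C@@H]23)ccc1O | target

**Step count.** Total: 8 steps. Longest linear sequence: 8 steps (1 → 3 → 7 → 8 → 10 → 12 → 13 → 15 → 16).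

**Steps most likely to fail**

Risk 1, step 7 (key step). What may go wrong:
- poor site selectivity on guaiacol (attack ortho to OH or para to OMe);
- arrest at the O-aryl acetal;
- loss of facial control through remote participation of the C1 acetate;
- acid-induced epimerisation of the p-hydroxybenzylic ether that has just been formed.

The fallback sets out from lactol 12 and returns to the route at target 16. It replaces the cationic arylation by carbonyl addition of a regiodefined aryl metal and a separate ring closure. Lactol 12 is treated at 0 °C in THF with an excess of [4-(benzyloxy)-3-methoxyphenyl]magnesium bromide F1 (from commercial 1-(benzyloxy)-4-bromo-2-methoxybenzene and Mg). The reagent deprotonates both hydroxyls and adds to the ring-opened aldehyde, giving the triol (2S,3R,4S)-2-[4-(benzyloxy)-3-methoxyphenyl]-4-{[4-(benzyloxy)-3-methoxyphenyl](hydroxy)methyl}-3-(hydroxymethyl)oxolan-3-ol F2 as carbinol epimers. Catalytic camphorsulfonic acid in CH2Cl2 at 0 °C should ionise the p-alkoxybenzylic alcohol; the primary hydroxyl captures the cation, so both epimers converge on ring A, giving (1R,2S,5S,6R)-2,6-bis[4-(benzyloxy)-3-methoxyphenyl]-3,7-dioxabicyclo[3.3.0]octan-1-ol F3. Ac2O/DMAP/Et3N acetylates the only free (tertiary) hydroxyl to give (1R,2S,5S,6R)-2,6-bis[4-(benzyloxy)-3-methoxyphenyl]-3,7-dioxabicyclo[3.3.0]octan-1-yl acetate F4. Hydrogenolysis (H2, Pd/C, EtOAc) of both benzyl ethers then gives 16.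

Risk 2, step 4. What may go wrong:
- incomplete reagent control if the tartrate and the existing stereocentre of 8 are mismatched;
- slow turnover because the diol ties up the Ti centre;
- loss of stereospecificity when the electron-rich benzylic epoxide opens through a free cation before the internal hydroxyl attacks, which would give the C2 epimer.

The fallback sets out from diol 8 and returns at compound 10. It separates epoxidation from ring closure and removes the dependence on alkoxide coordination. Shi epoxidation (D-fructose-derived ketone, 0.3 equiv, KHSO5, K2CO3 buffer, MeCN/dimethoxymethane/H2O, 0 °C) is a dioxirane epoxidation under basic buffered conditions. By analogy with trans-β-methylstyrene it is expected to give the same (2R,3R)-epoxide 9, now isolated. Ring closure with pyridinium p-toluenesulfonate in CH2Cl2 at low temperature then gives 10. This fallback makes no new compound (F0).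

Risk 3, step 1. What may go wrong:
- low conversion, because the butenolide is a weak acceptor and protodeboronation of the vinylboron reagent can outrun insertion;
- insufficient enantioselectivity.

The fallback sets out from furanone 1 and returns at compound 3. It replaces asymmetric catalysis by a racemic conjugate addition followed by resolution. Vinylmagnesium bromide with catalytic CuBr·SMe2 and Me3SiCl in THF at −78 °C gives racemic 4-ethenyloxolan-2-one F5. Ring opening with (S)-1-phenylethylamine (neat, 80 °C) gives two diastereomeric hydroxy amides. Crystallisation or chromatography isolates (3R)-3-(hydroxymethyl)-N-[(1S)-1-phenylethyl]pent-4-enamide F6. Hydrolysis with relactonisation (aq. H2SO4, dioxane, reflux) returns (R)-lactone 3.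

**Further compounds**
F1 | step 7 | [4-(benzyloxy)-3-methoxyphenyl]magnesium bromide | COc1cc([Mg]Br)ccc1OCc1ccccc1
F2 | step 7 | (2S,3R,4S)-2-[4-(benzyloxy)-3-methoxyphenyl]-4-{[4-(benzyloxy)-3-methoxyphenyl](hydroxy)methyl}-3-(hydroxymethyl)oxolan-3-ol, carbinol epimers | OC[C@@]1(O)[C@H](c2ccc(OCc3ccccc3)c(OC)c2)OC[C@H]1C(O)c4ccc(OCc5ccccc5)c(OC)c4
F3 | step 7 | (1R,2S,5S,6R)-2,6-bis[4-(benzyloxy)-3-methoxyphenyl]-3,7-dioxabicyclo[3.3.0]octan-1-ol | COc1cc([C@@H]2OC[C@@]3(O)[C@H](c4ccc(OCc5ccccc5)c(OC)c4)OC[C@@H]23)ccc1OCc1ccccc1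
F4 | step 7 | (1R,2S,5S,6R)-2,6-bis[4-(benzyloxy)-3-methoxyphenyl]-3,7-dioxabicyclo[3.3.0]octan-1-yl acetate | COc1cc([C@@H]2OC[C@@]3(OC(C)=O)[C@H](c4ccc(OCc5ccccc5)c(OC)c4)OC[C@@H]23)ccc1OCc1ccccc1
F0 | step 4 | none | none
F5 | step 1 | rac-4-ethenyloxolan-2-one | O=C1OCC(C=C)C1
F6 | step 1 | (3R)-3-(hydroxymethyl)-N-[(1S)-1-phenylethyl]pent-4-enamide | C=C[C@H](CO)CC(=O)N[C@@H](C)c1ccccc1
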